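## Retrosynthetic overview

1. Target 13 ⇒ flat, achiral aryl farnesyl ether 10. The C1'–C5 bond is formed last, by a catalytic enantioselective para-Claisen cascade (Claisen shift O8→C7, then Cope shift C7→C5). The same operation dearomatises ring A, sets C5 and, after fluoride, frees the C6/C8 vinylogous acid.
2. Enabling feature: in carbocyclic ring A (C4a-C5-C6-C7-C8-C8a), C5 lies para to O8. The ortho carbon C7 and the para carbon C5 both carry methyl groups, so neither dienone can re-aromatise. O8 sits beside the lactone carbonyl C1=O of pyranone ring B, a rigid two-point binding site for a chiral Lewis acid.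
3. 10 ⇒ isocoumarin 8 + (2E,6E)-farnesol 9 by Mitsunobu etherification at O8. O6 is held as a TBS ether, which leaves again in the key operation.
4. Ring B ⇒ lateral acylation of ortho-toluate 4 followed by enol-lactonisation. The C5 methyl group ⇒ formylation/hydrogenolysis of methyl atratate 1.
5. Ring order: ring A is bought with 1, ring B is closed in step 4, and no ring is formed afterwards.

Key step: step 7

Numbering: isochromene numbers are used for the bicycle and primed numbers for the farnesyl chain. Ring A is the carbocycle and ring B is the pyranone.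

Assumption: (S,S)-t-Bu-box, 2,2'-(propane-2,2-diyl)bis[(4S)-4-tert-butyl-4,5-dihydrooxazole], is taken to steer the chain over the face of ring A that leads to 5S. If the sense proves opposite, the equally available (R,R)-ligand is used and nothing else changes.

## Route

Step 1
Reactants: 1 methyl atratate (methyl 2,4-dihydroxy-3,6-dimethylbenzoate)
Product: 2 methyl 3-formyl-4,6-dihydroxy-2,5-dimethylbenzoate
Conditions: Cl2CHOMe, TiCl4, CH2Cl2, 0 °C → rt; then 1 M HCl (aq)
Reagents that add atoms: dichloromethyl methyl ether, COC(Cl)Cl; water, O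
Why: Rieche formylation, an electrophilic aromatic substitution in which the TiCl4-activated dichloromethyl ether can attack only the one free ring carbon (ortho to the 4-OH, para to the 2-OH), and aqueous work-up should deliver the aldehyde; no stereocenter is formed.

Step 2
Reactants: 2 methyl 3-formyl-4,6-dihydroxy-2,5-dimethylbenzoate
Product: 3 methyl 2,4-dihydroxy-3,5,6-trimethylbenzoate
Conditions: H2 (4 bar), 10% Pd/C, AcOH, 40 °C
Reagents that add atoms: none
Why: Exhaustive catalytic hydrogenolysis of an ortho-hydroxyaryl aldehyde, whose benzylic C–O bond is activated by the ortho and para oxygen substituents, should turn CHO into CH3 while ester and arene stay untouched.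

Step 3
Reactants: 3 methyl 2,4-dihydroxy-3,5,6-trimethylbenzoate
Product: 4 methyl 2,4-bis(methoxymethoxy)-3,5,6-trimethylbenzoate
Conditions: NaH, MOMCl, DMF, 0 °C → rt
Reagents that add atoms: chloromethyl methyl ether, COCCl
Why: Williamson-type O-alkylation (MOM protection), in which NaH also breaks the hydrogen bond of the 2-OH and the hard electrophile reacts at oxygen, should mask both acidic protons ahead of the amide base.

Step 4
Reactants: 4 methyl 2,4-bis(methoxymethoxy)-3,5,6-trimethylbenzoate
Product: 7 6,8-dihydroxy-3,5,7-trimethyl-1H-isochromen-1-one, via benzylic lithium species 5 (not isolated), via keto ester 6 (not isolated)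
Conditions: LiN(i-Pr)2, THF, −78 °C; MeC(O)N(OMe)Me, −78 → 0 °C; 1 M HCl quench; crude 6 in 4 M HCl (aq)/1,4-dioxane, 80 °C
Reagents that add atoms: N-methoxy-N-methylacetamide, CC(=O)N(C)OC
Why: Lateral lithiation of an ortho-toluate (only the methyl group ortho to the doubly flanked, self-condensation-proof ester is acidified), acylation by an N-methoxy-N-methyl amide that prevents over-addition, then acid hydrolysis of both MOM acetals and 6-exo-trig enol-lactonisation onto the ester should close ring B.

Step 5
Reactants: 7 6,8-dihydroxy-3,5,7-trimethyl-1H-isochromen-1-one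
Product: 8 6-(tert-butyldimethylsilyloxy)-8-hydroxy-3,5,7-trimethyl-1H-isochromen-1-one
Conditions: TBSCl (1.1 equiv), imidazole, DMF, rt
Reagents that add atoms: tert-butyldimethylsilyl chloride, CC(C)(C)[Si](C)(C)Cl
Why: Chemoselective silylation, since the 8-OH is locked in a hydrogen bond to the lactone carbonyl while the more acidic, unchelated 6-OH (para to the carbonyl-bearing carbon) should react first.

Step 6
Reactants: 8 6-(tert-butyldimethylsilyloxy)-8-hydroxy-3,5,7-trimethyl-1H-isochromen-1-one; 9 (2E,6E)-farnesol
Product: 10 6-(tert-butyldimethylsilyloxy)-8-[(2E,6E)-farnesyloxy]-3,5,7-trimethyl-1H-isochromen-1-one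
Conditions: PPh3, DIAD, toluene/THF, 0 °C → rt
Reagents that add atoms: none
Why: Mitsunobu etherification, in which the primary allylic alcohol is activated in situ and displaced at C1' in SN2 fashion by phenol O8 under neutral conditions, should spare the silyl ether, the pyranone and both E alkenes and avoid C-alkylation.

Step 7
Reactants: 10 6-(tert-butyldimethylsilyloxy)-8-[(2E,6E)-farnesyloxy]-3,5,7-trimethyl-1H-isochromen-1-one
Product: 13 (5S)-8-hydroxy-3,5,7-trimethyl-5-[(2E,6E)-farnesyl]-1H-isochromene-1,6(5H)-dione (target), via ortho-dienone 11 (not isolated), via silyl para-dienone 12 (not isolated)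
Conditions: [Cu((S,S)-t-Bu-box)](SbF6)2 (20 mol %), 4 Å MS, CH2Cl2, −20 °C → rt; then Et3N·3HF, THF, 0 °C
Reagents that add atoms: none
Why: Proposed new method: divalent copper binds O8 and the carbonyl oxygen on C1 in a six-membered chelate, which weakens the O8–C1' bond and triggers a chair-like aromatic Claisen [3,3] shift of C3' onto C7 (11); since C7 bears a methyl group 11 cannot enolise and instead relieves its two adjacent quaternary carbons by a chair-like Cope [3,3] shift that forms the C1'–C5 bond (12), and fluoride then frees the vinylogous acid, which settles as the C8 enol hydrogen-bonded to C1=O (13). The closest known reaction types are the para-Claisen rearrangement of 2,6-disubstituted aryl prenyl ethers, including dearomatising cases steered by chiral aluminium Lewis acids, and the copper bis(oxazoline)-catalysed enantioselective Claisen rearrangement of allyl vinyl ethers and allyl naphthyl ethers that hold an ester carbonyl beside the ether oxygen; new is their union on an isocoumarin that carries a farnesyl chain. No ring is closed, the two shifts merely pass through six-membered cyclic transition states. C5, the only stereocenter kept, is controlled by the ligand: the tert-butyl group beside O8 pushes the out-of-plane O–CH2 chain onto one face of ring A, both shifts are suprafacial on that face, so the configuration written at C7 (and C3') in 11 is handed on to C5 while C7 and C3' turn planar again. The step needs C5 rather than C7, C8a or oxygen, linear rather than branched attachment, retention of the 2'E alkene and one alkylation only, and the substrate secures all four: C1' can reach only the carbon para to O8 (a first shift to C8a would lead on to the same C5 on the same face), two allyl inversions restore the linear chain, the chair–chair passage returns the E geometry, and the one-to-one tether rules out a second farnesylation of the acidic product. The loss of benzenoid aromaticity is paid for by the vinylogous ester in 12, the 2-pyranone ring B that stays intact, the relief of crowding in hexasubstituted ring A and the tighter chelation of the C8/C1 dicarbonyl unit.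

## Compound list

1 | methyl atratate (methyl 2,4-dihydroxy-3,6-dimethylbenzoate) | COC(=O)c1c(C)cc(O)c(C)c1O | starting material
2 | methyl 3-formyl-4,6-dihydroxy-2,5-dimethylbenzoate | COC(=O)c1c(C)c(C=O)c(O)c(C)c1O | intermediate
3 | methyl 2,4-dihydroxy-3,5,6-trimethylbenzoate | COC(=O)c1c(C)c(C)c(O)c(C)c1O | intermediate
4 | methyl 2,4-bis(methoxymethoxy)-3,5,6-trimethylbenzoate | COC(=O)c1c(C)c(C)c(OCOC)c(C)c1OCOC | intermediate
5 | [2-(methoxycarbonyl)-3,5-bis(methoxymethoxy)-4,6-dimethylbenzyl]lithium | [Li]Cc1c(C)c(OCOC)c(C)c(OCOC)c1C(=O)OC | intermediate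
6 | methyl 2,4-bis(methoxymethoxy)-3,5-dimethyl-6-(2-oxopropyl)benzoate | COC(=O)c1c(CC(C)=O)c(C)c(OCOC)c(C)c1OCOC | intermediate
7 | 6,8-dihydroxy-3,5,7-trimethyl-1H-isochromen-1-one | Cc1cc2c(C)c(O)c(C)c(O)c2c(=O)o1 | intermediate
8 | 6-(tert-butyldimethylsilyloxy)-8-hydroxy-3,5,7-trimethyl-1H-isochromen-1-one | Cc1cc2c(C)c(O[Si](C)(C)C(C)(C)C)c(C)c(O)c2c(=O)o1 | intermediate
9 | (2E,6E)-farnesol | CC(C)=CCC/C(C)=C/CC/C(C)=C/CO | starting material
10 | 6-(tert-butyldimethylsilyloxy)-8-[(2E,6E)-farnesyloxy]-3,5,7-trimethyl-1H-isochromen-1-one | CC(C)=CCC/C(C)=C/CC/C(C)=C/COc1c(C)c(O[Si](C)(C)C(C)(C)C)c(C)c2cc(C)oc(=O)c12 | intermediate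
11 | (7S)-6-(tert-butyldimethylsilyloxy)-3,5,7-trimethyl-7-[(3S,6E)-3,7,11-trimethyldodeca-1,6,10-trien-3-yl]-1H-isochromene-1,8(7H)-dione | C=C[C@](C)(CC/C=C(\C)CCC=C(C)C)[C@]1(C)C(=O)c2c(cc(C)oc2=O)C(C)=C1O[Si](C)(C)C(C)(C)C | intermediate
12 | (5S)-6-(tert-butyldimethylsilyloxy)-3,5,7-trimethyl-5-[(2E,6E)-farnesyl]-1H-isochromene-1,8(5H)-dione | CC(C)=CCC/C(C)=C/CC/C(C)=C/C[C@]1(C)C(O[Si](C)(C)C(C)(C)C)=C(C)C(=O)c2c1cc(C)oc2=O | intermediate
13 | (5S)-8-hydroxy-3,5,7-trimethyl-5-[(2E,6E)-3,7,11-trimethyldodeca-2,6,10-trien-1-yl]-1H-isochromene-1,6(5H)-dione | CC(C)=CCC/C(C)=C/CC/C(C)=C/C[C@]1(C)C(=O)C(C)=C(O)c2c1cc(C)oc2=O | target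

## Step count and risks

Total step count: 7. Longest linear sequence: 7 steps (1 → 13). Farnesol 9 enters unchanged at step 6.

**1. Step 7 (the labelled step).**
- What may go wrong:
  - The copper-bound allylic C–O bond may break heterolytically to an ion pair, which would erode regio- and enantiocontrol and open the way to cationic polyene cyclisation.
  - Facial discrimination by the ligand may be weak.
  - Turnover may be slow because the product chelates the metal.
- Fallback (known chemistry): it sets out from 7 and comes back at 13.
  - Diol 7 is treated with LiN(SiMe3)2 (2 equiv) and (2E,6E)-farnesyl bromide in THF at 0 °C. This is an alkylative dearomatisation of a C-methylated resorcinol.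
  - The racemic 5-farnesyl dienone F1 is separated from C7- and O-alkylated isomers by chromatography.
  - F1 is then resolved by preparative chromatography on a chiral stationary phase. The (5R)-enantiomer F2 is set aside and the (5S)-enantiomer is 13.

**2. Step 4.**
- What may go wrong:
  - Proton transfer from the enolisable amide to the benzylic anion may return 4.
  - Deprotonation may be incomplete because the neighbouring methyl group hinders the planar benzylic anion.
- Fallback: it sets out from 4 and comes back at 7.
  - The anion of 4 (LiN(i-Pr)2, 2.2 equiv, THF, −78 °C) is trapped with methyl chloroformate, a non-enolisable electrophile, to give the dimethyl homophthalate F3.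
  - The methylene group of F3 is now far more acidic and is C-acetylated (LiN(SiMe3)2, AcCl, THF, −78 °C) to the β-keto ester F4.
  - Heating in 6 M HCl/AcOH removes both MOM groups, hydrolyses and decarboxylates the aliphatic ester, and closes ring B to 7.

**3. Step 6.**
- What may go wrong:
  - Coupling may be sluggish at the hydrogen-bonded, doubly flanked 8-OH.
  - The activated alcohol may then be consumed by alkylation of the hydrazide.
- Fallback: it sets out from 3 and comes back at 10. It changes the order of events, so that the ether is made before ring B exists.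
  - Compound 3 is silylated at the unchelated 4-OH (TBSCl, imidazole, DMF) to the silyl ether F5.
  - The sodium phenoxide of F5 (NaH, DMF, 0 °C) can be used here because no base-labile pyranone is present yet. It is alkylated with (2E,6E)-farnesyl bromide to the aryl farnesyl ether F6.
  - Lateral lithiation (LiN(i-Pr)2, THF, −78 °C) and acylation with N-methoxy-N-methylacetamide give the keto ester F7.
  - DBU in MeCN at 40 °C closes ring B by enolate O-acylation to 10.

## Further compounds

F1 | step 7 | racemic 8-hydroxy-3,5,7-trimethyl-5-[(2E,6E)-farnesyl]-1H-isochromene-1,6(5H)-dione | CC(C)=CCC/C(C)=C/CC/C(C)=C/CC1(C)C(=O)C(C)=C(O)c2c1cc(C)oc2=O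
F2 | step 7 | (5R)-8-hydroxy-3,5,7-trimethyl-5-[(2E,6E)-farnesyl]-1H-isochromene-1,6(5H)-dione | CC(C)=CCC/C(C)=C/CC/C(C)=C/C[C@@]1(C)C(=O)C(C)=C(O)c2c1cc(C)oc2=O
F3 | step 4 | methyl 2-(2-methoxy-2-oxoethyl)-4,6-bis(methoxymethoxy)-3,5-dimethylbenzoate | COC(=O)Cc1c(C)c(OCOC)c(C)c(OCOC)c1C(=O)OC
F4 | step 4 | methyl 2-(1-methoxy-1,3-dioxobutan-2-yl)-4,6-bis(methoxymethoxy)-3,5-dimethylbenzoate (racemic, enolisable) | COC(=O)C(C(C)=O)c1c(C)c(OCOC)c(C)c(OCOC)c1C(=O)OC
F5 | step 6 | methyl 4-(tert-butyldimethylsilyloxy)-2-hydroxy-3,5,6-trimethylbenzoate | COC(=O)c1c(C)c(C)c(O[Si](C)(C)C(C)(C)C)c(C)c1O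
F6 | step 6 | methyl 4-(tert-butyldimethylsilyloxy)-2-[(2E,6E)-farnesyloxy]-3,5,6-trimethylbenzoate | COC(=O)c1c(C)c(C)c(O[Si](C)(C)C(C)(C)C)c(C)c1OC/C=C(\C)CC/C=C(\C)CCC=C(C)C
F7 | step 6 | methyl 4-(tert-butyldimethylsilyloxy)-2-[(2E,6E)-farnesyloxy]-3,5-dimethyl-6-(2-oxopropyl)benzoate | COC(=O)c1c(CC(C)=O)c(C)c(O[Si](C)(C)C(C)(C)C)c(C)c1OC/C=C(\C)CC/C=C(\C)CCC=C(C)C
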